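**Plan**
- The retrosynthesis first cuts the methoxymethyl O–C bond on ring A and returns ring B (the 4-hydroxyphenyl ring) to a 4-alkylcyclohex-2-enone.
- Ring B carries only the chain at its ipso carbon and an oxygen para to it. The enone is therefore cut at the ipso–ortho ring bond (Michael) and at the ortho–meta ring bond on the other side of the ipso carbon (aldol), which gives a linear C11 keto aldehyde and but-3-en-2-one.
- The aryl–C(=O) bond at ring A is then cut to a lithiated 3-methoxyphenol methoxymethyl ether and the N-methoxy-N-methylamide of undec-10-enoic acid.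
- Forward: ring A is acylated, the alkene terminus is taken to the aldehyde, ring B is annulated onto the chain end and dehydrogenated, and the methoxymethyl group is removed last.
- The target has no stereocenter. The one stereocenter formed on the way (C4 of the cyclohexenone) is racemic and disappears on aromatisation.

Key step: step 6

**Step 1**
Reactants: 1 3-methoxyphenol
Product: 2 1-methoxy-3-(methoxymethoxy)benzene
Conditions: NaH, MOMCl, DMF, 0 °C to rt
Reagents that add atoms: chloromethyl methyl ether, COCCl
Why: Williamson-type O-alkylation of the sodium phenoxide gives the methoxymethyl ether, which later directs lithiation together with the methoxy group.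

**Step 2**
Reactants: 3 undec-10-enoic acid
Product: 5 N-methoxy-N-methylundec-10-enamide, via acyl imidazole 4 (not isolated)
Conditions: 1,1'-carbonyldiimidazole, CH2Cl2, rt; then MeNH(OMe)·HCl, rt
Reagents that add atoms: N,O-dimethylhydroxylamine hydrochloride, CNOC.Cl
Why: Activation of the acid as the acyl imidazole and aminolysis is a standard Weinreb amide formation that leaves the terminal alkene untouched.

**Step 3**
Reactants: 2 1-methoxy-3-(methoxymethoxy)benzene; 5 N-methoxy-N-methylundec-10-enamide
Product: 8 1-[2-methoxy-6-(methoxymethoxy)phenyl]undec-10-en-1-one, via aryllithium 6 (not isolated), via tetrahedral lithium adduct 7 (not isolated)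
Conditions: n-BuLi, THF, 0 °C; then 5, −78 °C to 0 °C; H2O quench
Reagents that add atoms: none
Why: Directed ortho-metalation takes place at the position flanked by both oxygen substituents, and the Weinreb ketone synthesis stops at the chelated tetrahedral adduct, which collapses to the ketone only on quenching.

**Step 4**
Reactants: 8 1-[2-methoxy-6-(methoxymethoxy)phenyl]undec-10-en-1-one
Product: 10 11-hydroxy-1-[2-methoxy-6-(methoxymethoxy)phenyl]undecan-1-one, via B-alkyl-9-BBN adduct 9 (not isolated)
Conditions: 9-BBN (1.1 equiv), THF, 0 °C to rt; then NaOH (3 M aq), H2O2 (30% aq), 0 °C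
Reagents that add atoms: hydrogen peroxide, OO
Why: Anti-Markovnikov hydroboration–oxidation of the terminal alkene should outpace reduction of the ketone, because 9-BBN adds quickly to monosubstituted alkenes while the carbonyl is shielded by two ortho substituents.

**Step 5**
Reactants: 10 11-hydroxy-1-[2-methoxy-6-(methoxymethoxy)phenyl]undecan-1-one
Product: 11 11-[2-methoxy-6-(methoxymethoxy)phenyl]-11-oxoundecanal
Conditions: TEMPO (10 mol%), PhI(OAc)2 (1.1 equiv), CH2Cl2, rt
Reagents that add atoms: none
Why: The oxoammonium-mediated TEMPO oxidation of a primary alcohol stops at the aldehyde under near-neutral conditions that the methoxymethyl ether should tolerate.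

**Step 6**
Reactants: 11 11-[2-methoxy-6-(methoxymethoxy)phenyl]-11-oxoundecanal; 12 but-3-en-2-one
Product: 16 4-{9-[2-methoxy-6-(methoxymethoxy)phenyl]-9-oxononyl}cyclohex-2-en-1-one (racemic), via diethylamine enamine 13 (not isolated), via Michael adduct 14 (not isolated), via aldol 15 (not isolated)
Conditions: 12 (1.5 equiv), Et2NH (0.3 equiv), MeCN, 0 °C to rt; volatiles evaporated; then KOH (aq), n-Bu4NOH (cat.), THF/Et2O, reflux, same flask
Reagents that add atoms: none
Why: Diethylamine condenses with the aldehyde of 11 to the enamine 13, whose nucleophilic carbon (the aldehyde alpha carbon, the future ipso carbon of ring B) adds to the CH2 terminus of 12; hydrolysis of the resulting iminium returns the amine and leaves the 1,5-keto aldehyde 14. Hydroxide then forms the methyl ketone enolate, which attacks the aldehyde carbon to give the aldol 15 and, after E1cB loss of water, the conjugated enone 16. The closest known reaction type is the Stork enamine Michael addition and Robinson annulation of alpha-unbranched aldehydes with methyl vinyl ketone to 4-alkylcyclohex-2-enones. The one ring formed, the six-membered carbocycle that becomes ring B, closes in a 6-(enolendo)-exo-trig aldol. The new stereocenter at C4 of the enone is under no control, arises racemic and is erased by the aromatisation in step 7. The step needs the amine to engage the aldehyde and not the C1 ketone, which the two ortho oxygen substituents flanking that ketone secure, and it needs a single Michael addition, which the branching created at the alpha carbon secures by slowing re-formation of the enamine.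

**Step 7**
Reactants: 16 4-{9-[2-methoxy-6-(methoxymethoxy)phenyl]-9-oxononyl}cyclohex-2-en-1-one (racemic)
Product: 17 9-(4-hydroxyphenyl)-1-[2-methoxy-6-(methoxymethoxy)phenyl]nonan-1-one
Conditions: Pd(O2CCF3)2 (5 mol%), 2-(dimethylamino)pyridine (10 mol%), TsOH·H2O (20 mol%), O2 (1 atm), DMSO, 80 °C
Reagents that add atoms: none
Why: Aerobic palladium-catalysed dehydrogenation of a cyclohexenone proceeds through a divalent palladium enolate and beta-hydride elimination to the cross-conjugated dienone, which tautomerises to the phenol; the hindered acyclic aryl ketone should react far more slowly, and any methoxymethyl ether lost to the acid additive would simply give the target early, the mixture converging in step 8.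

**Step 8**
Reactants: 17 9-(4-hydroxyphenyl)-1-[2-methoxy-6-(methoxymethoxy)phenyl]nonan-1-one
Product: 18 1-(2-hydroxy-6-methoxyphenyl)-9-(4-hydroxyphenyl)nonan-1-one (CNP0117926.0)
Conditions: HCl (2 M in MeOH), rt to 40 °C
Reagents that add atoms: none
Why: Acid-catalysed methanolysis of the aryl methoxymethyl acetal, assisted by the neighbouring carbonyl, should free the hydrogen-bonded ortho-hydroxy ketone without touching the methyl ether or the second phenol.

**Compound list**
1 | 3-methoxyphenol | COc1cccc(O)c1 | starting material
2 | 1-methoxy-3-(methoxymethoxy)benzene | COCOc1cccc(OC)c1 | intermediate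
3 | undec-10-enoic acid | C=CCCCCCCCCC(=O)O | starting material
4 | 1-(1H-imidazol-1-yl)undec-10-en-1-one | C=CCCCCCCCCC(=O)n1ccnc1 | intermediate (not isolated)
5 | N-methoxy-N-methylundec-10-enamide | C=CCCCCCCCCC(=O)N(C)OC | intermediate
6 | [2-methoxy-6-(methoxymethoxy)phenyl]lithium | [Li]c1c(OC)cccc1OCOC | intermediate (not isolated)
7 | lithium 1-[methoxy(methyl)amino]-1-[2-methoxy-6-(methoxymethoxy)phenyl]undec-10-en-1-olate | [Li]OC(CCCCCCCCC=C)(N(C)OC)c1c(OC)cccc1OCOC | intermediate (not isolated)
8 | 1-[2-methoxy-6-(methoxymethoxy)phenyl]undec-10-en-1-one | COCOc1cccc(OC)c1C(=O)CCCCCCCCC=C | intermediate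
9 | 11-(9-borabicyclo[3.3.1]nonan-9-yl)-1-[2-methoxy-6-(methoxymethoxy)phenyl]undecan-1-one | COCOc1cccc(OC)c1C(=O)CCCCCCCCCCB1C2CCCC1CCC2 | intermediate (not isolated)
10 | 11-hydroxy-1-[2-methoxy-6-(methoxymethoxy)phenyl]undecan-1-one | COCOc1cccc(OC)c1C(=O)CCCCCCCCCCO | intermediate
11 | 11-[2-methoxy-6-(methoxymethoxy)phenyl]-11-oxoundecanal | COCOc1cccc(OC)c1C(=O)CCCCCCCCCC=O | intermediate
12 | but-3-en-2-one | CC(=O)C=C | starting material
13 | (E)-11-(diethylamino)-1-[2-methoxy-6-(methoxymethoxy)phenyl]undec-10-en-1-one | COCOc1cccc(OC)c1C(=O)CCCCCCCC/C=C/N(CC)CC | intermediate (not isolated)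
14 | 2-{9-[2-methoxy-6-(methoxymethoxy)phenyl]-9-oxononyl}-5-oxohexanal (racemic) | COCOc1cccc(OC)c1C(=O)CCCCCCCCC(C=O)CCC(C)=O | intermediate (not isolated)
15 | 3-hydroxy-4-{9-[2-methoxy-6-(methoxymethoxy)phenyl]-9-oxononyl}cyclohexan-1-one (racemic, mixture of diastereomers) | COCOc1cccc(OC)c1C(=O)CCCCCCCCC1CCC(=O)CC1O | intermediate (not isolated)
16 | 4-{9-[2-methoxy-6-(methoxymethoxy)phenyl]-9-oxononyl}cyclohex-2-en-1-one (racemic) | COCOc1cccc(OC)c1C(=O)CCCCCCCCC1CCC(=O)C=C1 | intermediate
17 | 9-(4-hydroxyphenyl)-1-[2-methoxy-6-(methoxymethoxy)phenyl]nonan-1-one | COCOc1cccc(OC)c1C(=O)CCCCCCCCc1ccc(O)cc1 | intermediate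
18 | 1-(2-hydroxy-6-methoxyphenyl)-9-(4-hydroxyphenyl)nonan-1-one | COc1cccc(O)c1C(=O)CCCCCCCCc1ccc(O)cc1 | target

**Step count**
Total steps: 8. Longest linear sequence: 7 steps (from 1 through steps 1, 3, 4, 5, 6, 7, 8, or equally from 3 through steps 2 to 8).

**Steps most likely to fail**

Step 6. Under amine catalysis the free aldehyde and its enamine coexist, so self-aldol condensation of 11, oligomerisation of 12, a second Michael addition or incomplete ring closure may erode the annulation. The fallback separates the events with a stoichiometric, preformed enamine. It sets out from 11, which is condensed with piperidine over K2CO3 at 0 °C to give, after removal of excess amine, the enamine (E)-1-[2-methoxy-6-(methoxymethoxy)phenyl]-11-(piperidin-1-yl)undec-10-en-1-one F1. In toluene F1 should combine with 12 in an inverse-demand hetero-Diels–Alder addition to give the aminodihydropyran 1-[2-methoxy-6-(methoxymethoxy)phenyl]-9-[6-methyl-2-(piperidin-1-yl)-3,4-dihydro-2H-pyran-3-yl]nonan-1-one F2. Warming F2 with aqueous AcOH/NaOAc buffer should open it to 14 and carry it through 15 by aldol condensation. The fallback returns to the route at 16.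

Step 7. Catalyst turnover may stall before the second dehydrogenation, the chain may be dehydrogenated next to the aryl ketone, or partial acid loss of the methoxymethyl group may give mixtures. The fallback replaces the catalytic aerobic oxidation by a stoichiometric oxidation of an enol derivative. It sets out from 16, which is silylated under soft enolisation (TMSOTf, Et3N, CH2Cl2, −78 °C), where the unhindered enone should react in preference to the shielded aryl ketone, to give the dienol ether 1-[2-methoxy-6-(methoxymethoxy)phenyl]-9-{4-[(trimethylsilyl)oxy]cyclohexa-2,4-dien-1-yl}nonan-1-one F3. Saegusa–Ito oxidation with Pd(OAc)2 in MeCN should give the cross-conjugated dienone 4-{9-[2-methoxy-6-(methoxymethoxy)phenyl]-9-oxononyl}cyclohexa-2,5-dien-1-one F4, which is expected to tautomerise on work-up. The fallback returns to the route at 17.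

Step 4. The borane may reduce the aryl ketone alongside the hydroboration, or the alkaline peroxide may attack the ketone in a Baeyer–Villiger-type process. The fallback accepts the reduction instead of avoiding it. It sets out from 8, which is treated with excess BH3·THF and then NaOH/H2O2 to give the diol 1-[2-methoxy-6-(methoxymethoxy)phenyl]undecane-1,11-diol F5 (racemic). Oxidation of both alcohols with Dess–Martin periodinane (NaHCO3, CH2Cl2) should give the keto aldehyde directly. The fallback returns to the route at 11 and bypasses 10.

**Further compounds**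
F1 | step 6 | (E)-1-[2-methoxy-6-(methoxymethoxy)phenyl]-11-(piperidin-1-yl)undec-10-en-1-one | COCOc1cccc(OC)c1C(=O)CCCCCCCC/C=C/N1CCCCC1
F2 | step 6 | 1-[2-methoxy-6-(methoxymethoxy)phenyl]-9-[6-methyl-2-(piperidin-1-yl)-3,4-dihydro-2H-pyran-3-yl]nonan-1-one (mixture of diastereomers) | COCOc1cccc(OC)c1C(=O)CCCCCCCCC1CC=C(C)OC1N1CCCCC1
F3 | step 7 | 1-[2-methoxy-6-(methoxymethoxy)phenyl]-9-{4-[(trimethylsilyl)oxy]cyclohexa-2,4-dien-1-yl}nonan-1-one (racemic) | COCOc1cccc(OC)c1C(=O)CCCCCCCCC1CC=C(O[Si](C)(C)C)C=C1
F4 | step 7 | 4-{9-[2-methoxy-6-(methoxymethoxy)phenyl]-9-oxononyl}cyclohexa-2,5-dien-1-one | COCOc1cccc(OC)c1C(=O)CCCCCCCCC1C=CC(=O)C=C1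
F5 | step 4 | 1-[2-methoxy-6-(methoxymethoxy)phenyl]undecane-1,11-diol (racemic) | COCOc1cccc(OC)c1C(O)CCCCCCCCCCO
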